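Ring numbering: C1 (carbinol), C2 (CH), C3 (quaternary), C4 (CHBr), C5, C6. The cyclohexane is closed at C5–C6 by mercury-triggered cyclisation of an acyclic hexa-1,5-diene through its two terminal carbons, an arrested Cope process. It exploits the 1,4-relationship of the C1 oxygen and C4 bromine across C5–C6: mercury adds to the vinyl carbon (C4), trifluoroacetate to the isopropenyl carbon (C1), and a chair biased by the C2/C3 stereocentres sets both new centres. The precursor bears vinyl and isopropenyl groups on the C3/C2 pair, built by an enantioselective Ireland–Claisen rearrangement of a geranyl-type ester of a linalool-derived acid. Bromine then replaces mercury with retention.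

Key step: step 11

Assumption: (S)-(+)-linalool of high enantiomeric purity is taken as a commercial chiral-pool material.
Assumption: the (S,S)-configured boron controller of step 8 is taken to give the (2S,3R) acid 14; if the sense of induction is the opposite, its equally available (R,R) enantiomer is used.
Abbreviation: TBS = tert-butyldimethylsilyl.

Step 1
Reactants: 1 (S)-linalool
Product: 2 (S)-linalool TBS ether
Conditions: TBSOTf, 2,6-lutidine, CH2Cl2, −78 to 0 °C
Reagents that add atoms: tert-butyldimethylsilyl triflate CC(C)(C)[Si](C)(C)OS(=O)(=O)C(F)(F)F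
Why: Silyl ether formation with the triflate, which silylates hindered tertiary alcohols; no stereocentre is touched, and the ether later keeps this oxygen from capturing the ring cation.

Step 2
Reactants: 2 (S)-linalool TBS ether
Product: 4 (4S)-4-methyl-4-(TBS-oxy)hex-5-enal, via ozonide 3 (not isolated)
Conditions: O3, CH2Cl2, −78 °C (Sudan red 7B end point); then Me2S, −78 °C to rt
Reagents that add atoms: ozone [O-][O+]=O
Why: Chemoselective ozonolysis, in which the electron-rich trisubstituted alkene is consumed far faster than the vinyl group next to the silyloxy-bearing carbon, and the ozonide is reduced to the aldehyde by the sulfide.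

Step 3
Reactants: 4 (4S)-4-methyl-4-(TBS-oxy)hex-5-enal
Product: 5 (5S)-1,1,1-trichloro-5-methyl-5-(TBS-oxy)hept-6-en-2-ol (both C2 epimers)
Conditions: CHCl3, LiN(SiMe3)2, THF, −78 °C; aqueous work-up
Reagents that add atoms: chloroform ClC(Cl)Cl
Why: 1,2-Addition of trichloromethyllithium, formed from chloroform faster than the aldehyde is enolised, gives the trichloromethyl carbinol, whose new centre is irrelevant because it becomes CH2 in the next step.

Step 4
Reactants: 5 (5S)-1,1,1-trichloro-5-methyl-5-(TBS-oxy)hept-6-en-2-ol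
Product: 6 (5S)-5-methyl-5-(TBS-oxy)hept-6-enoic acid
Conditions: NaBH4, NaOH, tBuOH/H2O, 55 °C; work-up at pH 4
Reagents that add atoms: sodium hydroxide [Na+].[OH-]
Why: Jocic–Reeve-type one-carbon homologation, in which the alkoxide closes to a gem-dichloroepoxide, borohydride opens it at the former carbinol carbon and the resulting acyl chloride is hydrolysed to the carboxylate.

Step 5
Reactants: 7 geraniol
Product: 9 (2E,5E)-3,7-dimethylocta-2,5-diene-1,7-diol, via hydroperoxide 8 (not isolated)
Conditions: O2, hν (visible), tetraphenylporphyrin (cat.), CH2Cl2, 0 °C; then PPh3, 0 °C to rt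
Reagents that add atoms: dioxygen O=O
Why: Schenck ene reaction of singlet oxygen at the more electron-rich 6,7-alkene with hydrogen abstraction from C5 gives the tertiary allylic hydroperoxide with an E-alkene, which the phosphine reduces; the regioisomeric secondary alcohol expected alongside is removed by chromatography.

Step 6
Reactants: 6 (5S)-5-methyl-5-(TBS-oxy)hept-6-enoic acid; 9 (2E,5E)-3,7-dimethylocta-2,5-diene-1,7-diol
Product: 10 (2E,5E)-7-hydroxy-3,7-dimethylocta-2,5-dien-1-yl (5S)-5-methyl-5-(TBS-oxy)hept-6-enoate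
Conditions: DCC, DMAP (cat.), CH2Cl2, 0 °C to rt
Reagents that add atoms: none
Why: Steglich esterification, selective for the primary allylic hydroxyl over the hindered tertiary one.

Step 7
Reactants: 10 hydroxy ester
Product: 11 (2E,5E)-3,7-dimethyl-7-(TBS-oxy)octa-2,5-dien-1-yl (5S)-5-methyl-5-(TBS-oxy)hept-6-enoate
Conditions: TBSOTf, 2,6-lutidine, CH2Cl2, −78 to 0 °C
Reagents that add atoms: tert-butyldimethylsilyl triflate CC(C)(C)[Si](C)(C)OS(=O)(=O)C(F)(F)F
Why: Silyl ether formation at the tertiary allylic alcohol, so that no free hydroxyl meets the boron reagent of the next step.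

Step 8
Reactants: 11 bis-silyl ester
Product: 14 (2S,3R)-3-methyl-2-[(3S)-3-methyl-3-(TBS-oxy)pent-4-en-1-yl]-3-[(2E)-4-methyl-4-(TBS-oxy)pent-2-en-1-yl]pent-4-enoic acid, via boron ketene acetal 12 (not isolated), via boryl ester 13 (not isolated)
Conditions: (4S,5S)-2-bromo-1,3-bis{[3,5-bis(trifluoromethyl)phenyl]sulfonyl}-4,5-diphenyl-1,3,2-diazaborolidine, iPr2NEt, CH2Cl2, −78 °C, then 4 °C; aqueous work-up
Reagents that add atoms: none
Why: Enantioselective Ireland–Claisen rearrangement through a chiral boron ketene acetal: the hindered amine in CH2Cl2 is expected to give the enolate with the alkyl chain cis to O–B, the chair with the E-alkene then fixes the (2S*,3R*) relationship of the new tertiary and quaternary centres, and the C2-symmetric sulfonamide ligand on boron selects the enolate face.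

Step 9
Reactants: 14 acid
Product: 16 (3S,4R)-4-methyl-3-[(3S)-3-methyl-3-(TBS-oxy)pent-4-en-1-yl]-4-[(2E)-4-methyl-4-(TBS-oxy)pent-2-en-1-yl]hex-5-en-2-one, via dilithium gem-diolate 15 (not isolated)
Conditions: MeLi (3.5 equiv), Et2O, 0 °C to rt; inverse aqueous quench
Reagents that add atoms: methyllithium [Li]C
Why: Addition of methyllithium to the lithium carboxylate stops at the gem-diolate, which gives the methyl ketone on hydrolysis; the α-stereocentre, flanked by a quaternary carbon, is not deprotonated.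

Step 10
Reactants: 16 methyl ketone
Product: 17 (3R,4R)-2,4-dimethyl-3-[(3S)-3-methyl-3-(TBS-oxy)pent-4-en-1-yl]-4-[(2E)-4-methyl-4-(TBS-oxy)pent-2-en-1-yl]hexa-1,5-diene
Conditions: Ph3PCH3Br, KN(SiMe3)2, THF, 0 to 40 °C
Reagents that add atoms: methyltriphenylphosphonium bromide C[P+](c1ccccc1)(c1ccccc1)c1ccccc1.[Br-]
Why: Wittig methylenation with the non-stabilised ylide; any enolisation should occur on the methyl side and leave the α-stereocentre untouched.

Step 11
Reactants: 17 diene
Product: 19 (1S,2S,3S,4S)-4-(bromomercurio)-1,3-dimethyl-2-[(3S)-3-methyl-3-(TBS-oxy)pent-4-en-1-yl]-3-[(2E)-4-methyl-4-(TBS-oxy)pent-2-en-1-yl]cyclohexan-1-ol, via bis(trifluoroacetate) 18 (not isolated)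
Conditions: Hg(OCOCF3)2 (1.1 equiv), MeNO2, −20 °C; then KBr, K2CO3, MeOH/H2O, 0 °C
Reagents that add atoms: mercury bis(trifluoroacetate) O=C(O[Hg]OC(=O)C(F)(F)F)C(F)(F)F; potassium bromide [K+].[Br-]
Why: Proposed new method: Hg(OCOCF3)2 binds the alkenes reversibly, and the only complex with a cyclisation outlet is the mercurinium ion of the vinyl group, whose CH2 terminus (future C5) is attacked by the CH2 terminus of the isopropenyl group (future C6) to give the tertiary C1 cation, which collapses with trifluoroacetate. The closest known reactions are mercury-induced polyene cyclisations with oxygen termination followed by brominative demercuration, and the cyclohexyl-cation stage of Cope rearrangements catalysed by divalent palladium and of 1,5-diene cyclisations started by divalent platinum, both of which begin at a monosubstituted alkene in this sense; with mercury this sense is not documented. The ring closes 6-endo with respect to both alkenes through a chair, the five-membered alternative being a 5-endo attack of the isopropenyl group that geometry forbids. In that chair the C2 and C3 chains are equatorial and the C3 methyl axial, so anti addition of mercury and carbon across the vinyl group sets C4 (mercury equatorial) and anti addition of carbon and trifluoroacetate across the isopropenyl group sets C1 (oxygen equatorial, methyl axial). The step needs site selectivity for the vinyl group: mercuration of the more electron-rich isopropenyl group is reversible and unproductive, the side-chain vinyl group and E-alkene are hindered and deactivated by allylic silyloxy groups, and the bulky silyl ether keeps the chain oxygen from capturing the cation. KBr and K2CO3 then exchange the ligand on mercury and cleave the labile tertiary trifluoroacetate.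

Step 12
Reactants: 19 organomercuric bromide
Product: 20 (1S,2S,3S,4S)-4-bromo-1,3-dimethyl-2-[(3S)-3-methyl-3-(TBS-oxy)pent-4-en-1-yl]-3-[(2E)-4-methyl-4-(TBS-oxy)pent-2-en-1-yl]cyclohexan-1-ol
Conditions: Br2, LiBr, pyridine, O2 atmosphere, dark, 0 °C to rt
Reagents that add atoms: bromine BrBr
Why: Brominative demercuration, a polar cleavage of the carbon–mercury bond by bromine in pyridine that should proceed with retention (oxygen suppresses the radical chain) and give the equatorial bromide; both remaining alkenes are deactivated by allylic silyloxy groups.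

Step 13
Reactants: 20 bis-silyl ether
Product: 21 (1S,2S,3S,4S)-4-bromo-2-[(3S)-3-hydroxy-3-methylpent-4-en-1-yl]-3-[(2E)-4-hydroxy-4-methylpent-2-en-1-yl]-1,3-dimethylcyclohexan-1-ol
Conditions: Bu4NF, THF, 45 °C
Reagents that add atoms: none
Why: Fluoride-mediated cleavage of both tertiary silyl ethers; the equatorial neopentyl-type bromide has no antiperiplanar hydrogen and should be inert to fluoride under these conditions.

Compound list
1 | (S)-(+)-linalool, (3S)-3,7-dimethylocta-1,6-dien-3-ol | C=C[C@@](C)(O)CCC=C(C)C | starting material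
2 | (S)-linalool TBS ether | C=C[C@@](C)(O[Si](C)(C)C(C)(C)C)CCC=C(C)C | intermediate
3 | ozonide (1,2,4-trioxolane) of the 6,7-alkene of 2 | C=C[C@@](C)(O[Si](C)(C)C(C)(C)C)CCC1OOC(C)(C)O1 | intermediate
4 | (4S)-4-methyl-4-(TBS-oxy)hex-5-enal | C=C[C@@](C)(O[Si](C)(C)C(C)(C)C)CCC=O | intermediate
5 | (5S)-1,1,1-trichloro-5-methyl-5-(TBS-oxy)hept-6-en-2-ol, both C2 epimers | C=C[C@@](C)(O[Si](C)(C)C(C)(C)C)CCC(O)C(Cl)(Cl)Cl | intermediate
6 | (5S)-5-methyl-5-(TBS-oxy)hept-6-enoic acid | C=C[C@@](C)(O[Si](C)(C)C(C)(C)C)CCCC(=O)O | intermediate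
7 | geraniol, (2E)-3,7-dimethylocta-2,6-dien-1-ol | C/C(=C\CO)CCC=C(C)C | starting material
8 | (2E,5E)-7-hydroperoxy-3,7-dimethylocta-2,5-dien-1-ol | C/C(=C\CO)C/C=C/C(C)(C)OO | intermediate
9 | (2E,5E)-3,7-dimethylocta-2,5-diene-1,7-diol | C/C(=C\CO)C/C=C/C(C)(C)O | intermediate
10 | (2E,5E)-7-hydroxy-3,7-dimethylocta-2,5-dien-1-yl (5S)-5-methyl-5-(TBS-oxy)hept-6-enoate | C=C[C@@](C)(O[Si](C)(C)C(C)(C)C)CCCC(=O)OC/C=C(\C)C/C=C/C(C)(C)O | intermediate
11 | (2E,5E)-3,7-dimethyl-7-(TBS-oxy)octa-2,5-dien-1-yl (5S)-5-methyl-5-(TBS-oxy)hept-6-enoate | C=C[C@@](C)(O[Si](C)(C)C(C)(C)C)CCCC(=O)OC/C=C(\C)C/C=C/C(C)(C)O[Si](C)(C)C(C)(C)C | intermediate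
12 | boron ketene acetal of 11, alkyl chain cis to O–B, boron carrying the (4S,5S)-bis-sulfonyl-diphenyl-diazaborolidine ligand | C=C[C@@](C)(O[Si](C)(C)C(C)(C)C)CC/C=C(\OB1N(S(=O)(=O)c2cc(C(F)(F)F)cc(C(F)(F)F)c2)[C@@H](c2ccccc2)[C@H](c2ccccc2)N1S(=O)(=O)c1cc(C(F)(F)F)cc(C(F)(F)F)c1)OC/C=C(\C)C/C=C/C(C)(C)O[Si](C)(C)C(C)(C)C | intermediate
13 | boryl ester of acid 14 (acyloxy-diazaborolidine) | C=C[C@@](C)(O[Si](C)(C)C(C)(C)C)CC[C@H](C(=O)OB1N(S(=O)(=O)c2cc(C(F)(F)F)cc(C(F)(F)F)c2)[C@@H](c2ccccc2)[C@H](c2ccccc2)N1S(=O)(=O)c1cc(C(F)(F)F)cc(C(F)(F)F)c1)[C@](C)(C/C=C/C(C)(C)O[Si](C)(C)C(C)(C)C)C=C | intermediate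
14 | (2S,3R)-3-methyl-2-[(3S)-3-methyl-3-(TBS-oxy)pent-4-en-1-yl]-3-[(2E)-4-methyl-4-(TBS-oxy)pent-2-en-1-yl]pent-4-enoic acid | C=C[C@@](C)(O[Si](C)(C)C(C)(C)C)CC[C@H](C(=O)O)[C@](C)(C/C=C/C(C)(C)O[Si](C)(C)C(C)(C)C)C=C | intermediate
15 | dilithium gem-diolate of ketone 16 | C=C[C@@](C)(O[Si](C)(C)C(C)(C)C)CC[C@H](C(C)(O[Li])O[Li])[C@](C)(C/C=C/C(C)(C)O[Si](C)(C)C(C)(C)C)C=C | intermediate
16 | (3S,4R)-4-methyl-3-[(3S)-3-methyl-3-(TBS-oxy)pent-4-en-1-yl]-4-[(2E)-4-methyl-4-(TBS-oxy)pent-2-en-1-yl]hex-5-en-2-one | C=C[C@@](C)(O[Si](C)(C)C(C)(C)C)CC[C@H](C(C)=O)[C@](C)(C/C=C/C(C)(C)O[Si](C)(C)C(C)(C)C)C=C | intermediate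
17 | (3R,4R)-2,4-dimethyl-3-[(3S)-3-methyl-3-(TBS-oxy)pent-4-en-1-yl]-4-[(2E)-4-methyl-4-(TBS-oxy)pent-2-en-1-yl]hexa-1,5-diene | C=C[C@@](C)(O[Si](C)(C)C(C)(C)C)CC[C@H](C(C)=C)[C@](C)(C/C=C/C(C)(C)O[Si](C)(C)C(C)(C)C)C=C | intermediate
18 | (1S,2S,3S,4S)-1,3-dimethyl-2-[(3S)-3-methyl-3-(TBS-oxy)pent-4-en-1-yl]-3-[(2E)-4-methyl-4-(TBS-oxy)pent-2-en-1-yl]-4-[(trifluoroacetoxy)mercurio]cyclohexyl trifluoroacetate | C=C[C@@](C)(O[Si](C)(C)C(C)(C)C)CC[C@H]1[C@](C)(C/C=C/C(C)(C)O[Si](C)(C)C(C)(C)C)[C@@H]([Hg]OC(=O)C(F)(F)F)CC[C@]1(C)OC(=O)C(F)(F)F | intermediate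
19 | (1S,2S,3S,4S)-4-(bromomercurio)-1,3-dimethyl-2-[(3S)-3-methyl-3-(TBS-oxy)pent-4-en-1-yl]-3-[(2E)-4-methyl-4-(TBS-oxy)pent-2-en-1-yl]cyclohexan-1-ol | C=C[C@@](C)(O[Si](C)(C)C(C)(C)C)CC[C@H]1[C@](C)(C/C=C/C(C)(C)O[Si](C)(C)C(C)(C)C)[C@@H]([Hg]Br)CC[C@]1(C)O | intermediate
20 | (1S,2S,3S,4S)-4-bromo-1,3-dimethyl-2-[(3S)-3-methyl-3-(TBS-oxy)pent-4-en-1-yl]-3-[(2E)-4-methyl-4-(TBS-oxy)pent-2-en-1-yl]cyclohexan-1-ol | C=C[C@@](C)(O[Si](C)(C)C(C)(C)C)CC[C@H]1[C@](C)(C/C=C/C(C)(C)O[Si](C)(C)C(C)(C)C)[C@@H](Br)CC[C@]1(C)O | intermediate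
21 | (1S,2S,3S,4S)-4-bromo-2-[(3S)-3-hydroxy-3-methylpent-4-en-1-yl]-3-[(2E)-4-hydroxy-4-methylpent-2-en-1-yl]-1,3-dimethylcyclohexan-1-ol | C=C[C@@](C)(O)CC[C@H]1[C@](C)(C/C=C/C(C)(C)O)[C@@H](Br)CC[C@]1(C)O | target

Total step count: 13. Longest linear sequence: 12 steps (steps 1–4 and 6–13, from (S)-linalool); step 5 is the one-step side branch from geraniol.

Steps most likely to fail

Step 11 (Proposed new method). Mercuration may settle on the isopropenyl group without returning. The C1 cation may lose a proton or undergo a hydride shift before trifluoroacetate captures it. The cyclohexyl cation may also reopen between C2 and C3, which would erase the stereochemical relay. The fallback uses known chemistry and gives up that relay. It sets out from 17: a Cope rearrangement (PdCl2(MeCN)2 cat., THF, rt, or toluene, 180 °C) through the chair with both chains equatorial gives the linear (3S,6E,10E,13E)-3,15-bis(TBS-oxy)-3,7,11,15-tetramethylhexadeca-1,6,10,13-tetraene F1. The established mercury trifluoroacetate cyclisation of such polyprenyl chains (Hg(OCOCF3)2, MeNO2, −20 °C, then KBr, K2CO3, MeOH/H2O) starts at the trisubstituted 10,11-alkene, closes the ring between C2 and C3 and ends at C1 with trifluoroacetate. It would give 19 through 18, together with the ring-mirrored material, formed through the (1R,2R,3R,4R) bis(trifluoroacetate) F2 and isolated as the (1R,2R,3R,4R) organomercuric bromide F3. Because the side-chain carbinol centre is unchanged, 19 and F3 are diastereomers and are separated by preparative HPLC; the route is rejoined at 19.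

Step 8. The [3,3] shift at the congested quaternary terminus may be slow, the Lewis acidic boron bromide may strip a tertiary silyl ether, and the level or sense of induction may disappoint. The fallback sets out from 11 and replaces reagent control by separation. A classical Ireland–Claisen rearrangement (LiN(iPr)2, THF/HMPA, Me3SiCl, −78 °C to rt) proceeds through the trimethylsilyl ketene acetal F4 (chain cis to OSi) and gives the trimethylsilyl ester of 14 F5 and the trimethylsilyl ester of its (2R,3S) diastereomer F6. Aqueous work-up then gives 14 and the (2R,3S) acid F7. The chair still fixes the relative C2/C3 configuration. The two diastereomeric acids are separated by crystallisation of their (R)-1-phenylethylammonium salts or by preparative HPLC, and the route is rejoined at 14.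

Step 10. The ylide may enolise the hindered ketone, leading to incomplete conversion or erosion of the α-stereocentre. The fallback sets out from 16 and uses a non-basic two-stage Peterson olefination: Me3SiCH2Li with CeCl3 (THF, −78 °C) adds to the carbonyl to give the β-hydroxysilane F8, and KH (THF, rt) eliminates it to 17, where the route is rejoined.

Further compounds
F1 | step 11 | (3S,6E,10E,13E)-3,15-bis(TBS-oxy)-3,7,11,15-tetramethylhexadeca-1,6,10,13-tetraene | C=C[C@@](C)(O[Si](C)(C)C(C)(C)C)CC/C=C(\C)CC/C=C(\C)C/C=C/C(C)(C)O[Si](C)(C)C(C)(C)C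
F2 | step 11 | (1R,2R,3R,4R) ring diastereomer of bis(trifluoroacetate) 18, side chain (3S) | C=C[C@@](C)(O[Si](C)(C)C(C)(C)C)CC[C@@H]1[C@@](C)(C/C=C/C(C)(C)O[Si](C)(C)C(C)(C)C)[C@H]([Hg]OC(=O)C(F)(F)F)CC[C@@]1(C)OC(=O)C(F)(F)F
F3 | step 11 | (1R,2R,3R,4R) ring diastereomer of organomercuric bromide 19, side chain (3S) | C=C[C@@](C)(O[Si](C)(C)C(C)(C)C)CC[C@@H]1[C@@](C)(C/C=C/C(C)(C)O[Si](C)(C)C(C)(C)C)[C@H]([Hg]Br)CC[C@@]1(C)O
F4 | step 8 | trimethylsilyl ketene acetal of 11, alkyl chain cis to OSiMe3 | C=C[C@@](C)(O[Si](C)(C)C(C)(C)C)CC/C=C(\O[Si](C)(C)C)OC/C=C(\C)C/C=C/C(C)(C)O[Si](C)(C)C(C)(C)C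
F5 | step 8 | trimethylsilyl ester of acid 14 | C=C[C@@](C)(O[Si](C)(C)C(C)(C)C)CC[C@H](C(=O)O[Si](C)(C)C)[C@](C)(C/C=C/C(C)(C)O[Si](C)(C)C(C)(C)C)C=C
F6 | step 8 | trimethylsilyl ester of the (2R,3S) diastereomer of acid 14 | C=C[C@@](C)(O[Si](C)(C)C(C)(C)C)CC[C@@H](C(=O)O[Si](C)(C)C)[C@@](C)(C/C=C/C(C)(C)O[Si](C)(C)C(C)(C)C)C=C
F7 | step 8 | (2R,3S)-3-methyl-2-[(3S)-3-methyl-3-(TBS-oxy)pent-4-en-1-yl]-3-[(2E)-4-methyl-4-(TBS-oxy)pent-2-en-1-yl]pent-4-enoic acid | C=C[C@@](C)(O[Si](C)(C)C(C)(C)C)CC[C@@H](C(=O)O)[C@@](C)(C/C=C/C(C)(C)O[Si](C)(C)C(C)(C)C)C=C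
F8 | step 10 | β-hydroxysilane from 16, (3S,4R)-2-hydroxy-2-(trimethylsilylmethyl) adduct, both carbinol epimers | C=C[C@@](C)(O[Si](C)(C)C(C)(C)C)CC[C@H](C(C)(O)C[Si](C)(C)C)[C@](C)(C/C=C/C(C)(C)O[Si](C)(C)C(C)(C)C)C=C
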